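## Retrosynthetic overview

1. The strategy rests on the aryltetralin half: C1 (diarylmethine), C2 (CH–CH2OH), C3 (C(OH)CH2OH), C4 (benzylic CH2) and the fusion carbons C4a/C8a, with C1–C8a para to the C6 methoxy group. This ring is the C-cyclised isomer of a second 2-aryl-3-hydroxymethyl-4-benzyl-4-hydroxytetrahydrofuran, so cutting C1–C8a leads to bis-tetrahydrofuran 26, in which only the isovanillyl phenol carries a pivalate.
2. Both tetrahydrofurans (O1–C2 bonds) come from bis-triol 22 by dehydrative closure; 22 comes from the bis(α-hydroxy-α-benzyl-γ-aryl lactone) 21.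
3. The 5,5'-biaryl bond is cut by a Suzuki–Miyaura disconnection into two α-benzyl lactones (vanillyl 13, isovanillyl 18), both made from one lactone 10; the two C4 carbinols are set together afterwards by enolate hydroxylation anti to the C3 substituent.
4. Lactone 10 (C2, C3) comes from an Evans syn-aldol reaction of a succinate imide with O-benzyl-5-bromovanillin.
5. Ring order: γ-lactone (made once, used twice), biaryl, two tetrahydrofurans, then the tetralin by isomerisation of one tetrahydrofuran.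

Key step: step 19

Remark (assumption): 4-(benzyloxy)-3-methoxybenzyl alcohol (11, the O-benzyl ether of vanillyl alcohol) and 5-bromovanillin are taken as purchasable. C2 of each tetrahydrofuran is re-formed under reversible, acid-mediated closure and is assumed to settle 2,3-trans as in the olivil series.

Abbreviations: Ar = 4-(benzyloxy)-3-bromo-5-methoxyphenyl; Van = 4-(benzyloxy)-3-methoxybenzyl; Iso = 4-methoxy-3-(triisopropylsilyloxy)benzyl; TBS = tert-butyldimethylsilyl; TIPS = triisopropylsilyl. Lactones and tetrahydrofurans are numbered alike: O1, C2 (aryl), C3 (CH2O), C4 (benzyl), C5 (C=O or CH2). Ring A is the biaryl ring of the isovanillyl half, ring B that of the vanillyl half.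

## Route

Step 1
Reactants: 1 5-bromovanillin
Product: 2 4-(benzyloxy)-3-bromo-5-methoxybenzaldehyde
Conditions: BnBr, K2CO3, DMF, 60 °C
Reagents that add atoms: benzyl bromide, BrCc1ccccc1
Why: Williamson ether synthesis on the phenoxide gives a benzyl ether that should survive every later base, hydride and acid step and fall only to hydrogenolysis.

Step 2
Reactants: 3 (S)-4-benzyloxazolidin-2-one; 4 methyl 4-chloro-4-oxobutanoate
Product: 5 methyl 4-[(S)-4-benzyl-2-oxooxazolidin-3-yl]-4-oxobutanoate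
Conditions: n-BuLi, THF, −78 °C; then 4, −78 → 0 °C
Reagents that add atoms: none
Why: N-acylation of the lithiated oxazolidinone auxiliary by the acid chloride, which reacts far faster than the methyl ester.

Step 3
Reactants: 5 methyl 4-[(S)-4-benzyl-2-oxooxazolidin-3-yl]-4-oxobutanoate; 2 4-(benzyloxy)-3-bromo-5-methoxybenzaldehyde
Product: 7 2,3-trans lactone imide (S)-4-benzyl-3-[(2S,3S)-2-Ar-5-oxotetrahydrofuran-3-carbonyl]oxazolidin-2-one, via syn-aldol adduct 6 (not isolated)
Conditions: Bu2BOTf, i-Pr2NEt, CH2Cl2, 0 °C; 2, −78 → 0 °C; pH 7 buffer, H2O2, MeOH; then PPTS (cat.), CH2Cl2, rt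
Reagents that add atoms: none
Why: Evans syn-aldol reaction of the Z boron enolate through a Zimmerman–Traxler chair, in which the (S)-benzyl auxiliary sets the (S) carbinol (C2) and the adjacent (S) centre (C3), followed by lactonisation of the new hydroxyl onto the methyl ester, which turns the syn adduct into the 2,3-trans γ-aryl lactone.

Step 4
Reactants: 7 2,3-trans lactone imide
Product: 8 (2S,3S)-2-Ar-5-oxotetrahydrofuran-3-carboxylic acid
Conditions: LiOH, H2O2, THF/H2O, 0 °C; Na2SO3; HCl to pH 2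
Reagents that add atoms: hydrogen peroxide, OO
Why: Lithium hydroperoxide attacks the exocyclic imide carbonyl selectively (standard auxiliary cleavage), and acidification re-closes any opened lactone without touching C2 or C3.

Step 5
Reactants: 8 (2S,3S)-2-Ar-5-oxotetrahydrofuran-3-carboxylic acid
Product: 9 (2S,3R)-2-Ar-3-(hydroxymethyl)-5-oxotetrahydrofuran
Conditions: BH3·SMe2, THF, 0 °C → rt
Reagents that add atoms: none
Why: Chemoselective borane reduction of the carboxylic acid through its acyloxyborane should leave the lactone, the aryl bromide and the benzyl ether intact.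

Step 6
Reactants: 9 (2S,3R)-2-Ar-3-(hydroxymethyl)-5-oxotetrahydrofuran
Product: 10 (2S,3R)-2-Ar-3-[(tert-butyldimethylsilyloxy)methyl]-5-oxotetrahydrofuran
Conditions: TBSCl, imidazole, CH2Cl2, 0 °C
Reagents that add atoms: tert-butyldimethylsilyl chloride, CC(C)(C)[Si](C)(C)Cl
Why: Silylation of the primary alcohol under weakly basic conditions, done at once so that the hydroxymethyl group cannot translactonise onto C5.

Step 7
Reactants: 11 4-(benzyloxy)-3-methoxybenzyl alcohol
Product: 12 4-(benzyloxy)-3-methoxybenzyl bromide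
Conditions: PBr3, Et2O, 0 °C
Reagents that add atoms: phosphorus tribromide, BrP(Br)Br
Why: Bromide displacement on the phosphite ester of a benzylic alcohol gives the bromide, which is used at once.

Step 8
Reactants: 10 silyl-protected lactone; 12 4-(benzyloxy)-3-methoxybenzyl bromide
Product: 13 (2S,3R,4S)-2-Ar-3-(TBSO-methyl)-4-Van-5-oxotetrahydrofuran
Conditions: LiN(SiMe3)2, THF, −78 °C; 12, −78 → −40 °C
Reagents that add atoms: none
Why: Alkylation of the lactone lithium enolate by the benzylic bromide, which should enter trans to the C3 silyloxymethyl group; this centre is flattened again in step 14, so its configuration is of no consequence.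

Step 9
Reactants: 14 isovanillin
Product: 15 4-methoxy-3-(triisopropylsilyloxy)benzaldehyde
Conditions: TIPSCl, imidazole, DMF, rt
Reagents that add atoms: triisopropylsilyl chloride, CC(C)[Si](Cl)(C(C)C)C(C)C
Why: Silylation of the phenol gives a base-, hydride- and acid-stable aryl silyl ether that marks this one phenol for later exchange to the pivalate.

Step 10
Reactants: 15 4-methoxy-3-(triisopropylsilyloxy)benzaldehyde
Product: 16 [4-methoxy-3-(triisopropylsilyloxy)phenyl]methanol
Conditions: NaBH4, MeOH/THF, 0 °C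
Reagents that add atoms: none
Why: Borohydride reduction of the aldehyde; the hindered aryl silyl ether is not attacked at 0 °C.

Step 11
Reactants: 16 [4-methoxy-3-(triisopropylsilyloxy)phenyl]methanol
Product: 17 4-(bromomethyl)-1-methoxy-2-(triisopropylsilyloxy)benzene
Conditions: PBr3, Et2O, 0 °C
Reagents that add atoms: phosphorus tribromide, BrP(Br)Br
Why: Same benzylic alcohol-to-bromide conversion as in step 7; the bromide is used at once.

Step 12
Reactants: 10 silyl-protected lactone; 17 4-(bromomethyl)-1-methoxy-2-(triisopropylsilyloxy)benzene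
Product: 18 (2S,3R,4S)-2-Ar-3-(TBSO-methyl)-4-Iso-5-oxotetrahydrofuran
Conditions: LiN(SiMe3)2, THF, −78 °C; 17, −78 → −40 °C
Reagents that add atoms: none
Why: Enolate alkylation as in step 8, trans to the C3 substituent, brings in the isovanillyl ring with its phenol differentiated from all others.

Step 13
Reactants: 13 vanillyl lactone bromide; 18 isovanillyl lactone bromide
Product: 20 unsymmetrical 5,5'-linked bis-lactone, via pinacol boronate 19 (not isolated)
Conditions: 13, B2pin2, Pd(dppf)Cl2 (5 mol%), KOAc, 1,4-dioxane, 90 °C; then 18, aq. K3PO4, 80 °C; citric acid work-up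
Reagents that add atoms: bis(pinacolato)diboron, CC1(C)OB(OC1(C)C)B1OC(C)(C)C(C)(C)O1 (its boron stays in intermediate 19 only)
Why: Miyaura borylation of 13 followed in the same flask by Suzuki–Miyaura coupling with 18 should give the unsymmetrical biaryl without a statistical step, the acidic work-up re-closing any lactone opened by the aqueous base.

Step 14
Reactants: 20 unsymmetrical bis-lactone
Product: 21 bis(α-hydroxy lactone), each ring (2S,3R,4S) with C4–OH trans to the C3 substituent
Conditions: KN(SiMe3)2 (2.5 equiv), THF, −78 °C; 2-(phenylsulfonyl)-3-phenyloxaziridine (3 equiv), −78 °C; NH4Cl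
Reagents that add atoms: 2-(phenylsulfonyl)-3-phenyloxaziridine, O=S(=O)(c1ccccc1)N1OC1c1ccccc1
Why: Two-directional enolate hydroxylation by the N-sulfonyloxaziridine, in which oxygen should be delivered to each planar enolate from the face anti to the C3 silyloxymethyl group, so that both C4 carbinols are set by substrate control with the benzyl group cis to C3–CH2O.

Step 15
Reactants: 21 bis(α-hydroxy lactone)
Product: 22 bis-triol (each half ArCH(OH)–CH(CH2OTBS)–C(OH)(benzyl)–CH2OH)
Conditions: LiAlH4, THF, 0 °C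
Reagents that add atoms: none
Why: Hydride reduction of both lactones to 1,4-diols turns C5 into the neopentyl CH2OH and should leave the silyl ethers, the benzyl ethers and all stereocentres untouched.

Step 16
Reactants: 22 bis-triol
Product: 23 bis-tetrahydrofuran, each ring (2S,3R,4S), three aryl benzyl ethers, isovanillyl O-TIPS, both CH2OH free
Conditions: CSA (0.3 equiv), CH2Cl2/MeOH 9:1, 0 °C → rt
Reagents that add atoms: none
Why: Acid methanolysis removes the two primary silyl ethers, and each benzylic carbinol then ionises to a para-benzyloxybenzyl cation that the C5 hydroxyl captures 5-exo (dehydrative SN1 etherification, known for 1-aryl-1,4-diols in tetrahydrofuran lignan work), C2 being re-formed with the aryl group trans to C3–CH2OH; O-capture should be far faster than arene attack, and the O-benzylated ethers re-ionise only sluggishly.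

Step 17
Reactants: 23 bis-tetrahydrofuran
Product: 25 isovanillyl pivalate of the bis-tetrahydrofuran, via free isovanillyl phenol 24 (not isolated)
Conditions: Bu4NF (1.05 equiv), THF, −20 °C; then PivCl (1.1 equiv), −20 → 0 °C
Reagents that add atoms: pivaloyl chloride, CC(C)(C)C(Cl)=O
Why: Fluoride cleaves the aryl silyl ether and the tetrabutylammonium phenoxide formed is acylated in the same flask (desilylative acylation), the phenoxide outrunning the neutral primary and tertiary alcohols toward the hindered acyl chloride.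

Step 18
Reactants: 25 isovanillyl pivalate
Product: 26 bis-tetrahydrofuran precursor (isovanillyl O-pivalate; ring A, ring B and vanillyl phenols free)
Conditions: H2 (1 atm), Pd/C (10%), EtOAc/EtOH, rt
Reagents that add atoms: none
Why: Hydrogenolysis of the three aryl benzyl ethers, which in neutral EtOAc should be cleaved much faster than the cyclic benzylic C2–O bonds, while the aryl pivalate is inert.

Step 19
Reactants: 26 bis-tetrahydrofuran precursor
Product: 28 tetralin–tetrahydrofuran mono-pivalate with tetralin (1S,2S,3S), via ring-opened quinone methide 27 (not isolated)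
Conditions: TFA (5 equiv), CH2Cl2/HFIP 4:1, 0 °C → rt; NaHCO3 quench when 26 is consumed
Reagents that add atoms: none
Why: Acid protonates the ring oxygen of either tetrahydrofuran and the free para-phenol of ring A or ring B pushes out O1, giving the ring-opened p-quinone methide 27 (as its conjugate acid) with C5 released as CH2OH; this is the known acid isomerisation of olivil-type 2-aryltetrahydrofurans to cycloolivil-type aryltetralins, a cationic Friedel–Crafts cycloalkylation. The six-membered carbocycle closes when vanillyl C6, para to its methoxy group, attacks the exocyclic methide carbon: 6-exo-trig with respect to the quinone methide C=C and endo with respect to the arene π bond; rearomatisation makes this irreversible, whereas O-recapture only returns the tetrahydrofuran. The new stereocentre C1 is controlled by the neighbouring C2 centre, the aryl group taking the pseudo-equatorial position trans to the C2 hydroxymethyl group in a half-chair transition state, and C2 and C3 are not touched. Half-selectivity is needed because both rings ionise: in the isovanillyl half the carbons ortho to the benzylic CH2 are para or ortho to the pivaloyloxy group and only meta to methoxy, so this arene should be far less nucleophilic and its cation should simply re-close to the 2,3-trans tetrahydrofuran. Within the vanillyl ring, C6 should win over the hindered C2 (between CH2 and OMe) by para activation, and the reaction is quenched once 26 is gone so that the second half has no time to close.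

Step 20
Reactants: 28 tetralin–tetrahydrofuran mono-pivalate
Product: 29 target CNP0252244.1
Conditions: K2CO3, MeOH, rt, argon
Reagents that add atoms: none
Why: Base-mediated methanolysis (transesterification) of the aryl pivalate releases the isovanillyl phenoxide as a good leaving group; the polyol, the tetrahydrofuran and the tetralin are base-stable.

## Compound list

1 | 5-bromovanillin (3-bromo-4-hydroxy-5-methoxybenzaldehyde) | COc1cc(C=O)cc(Br)c1O | starting material
2 | 4-(benzyloxy)-3-bromo-5-methoxybenzaldehyde | COc1cc(C=O)cc(Br)c1OCc1ccccc1 | intermediate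
3 | (S)-4-benzyloxazolidin-2-one | O=C1N[C@@H](Cc2ccccc2)CO1 | starting material
4 | methyl 4-chloro-4-oxobutanoate | COC(=O)CCC(Cl)=O | starting material
5 | methyl 4-[(S)-4-benzyl-2-oxooxazolidin-3-yl]-4-oxobutanoate | COC(=O)CCC(=O)N1[C@@H](Cc2ccccc2)COC1=O | intermediate
6 | methyl (3S,4S)-4-Ar-3-[(S)-4-benzyl-2-oxooxazolidine-3-carbonyl]-4-hydroxybutanoate (syn-aldol adduct) | COC(=O)C[C@H](C(=O)N1[C@@H](Cc2ccccc2)COC1=O)[C@H](O)c1cc(OC)c(OCc2ccccc2)c(Br)c1 | intermediate
7 | (S)-4-benzyl-3-[(2S,3S)-2-Ar-5-oxotetrahydrofuran-3-carbonyl]oxazolidin-2-one (2,3-trans) | O=C1C[C@H](C(=O)N2[C@@H](Cc3ccccc3)COC2=O)[C@@H](c2cc(OC)c(OCc3ccccc3)c(Br)c2)O1 | intermediate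
8 | (2S,3S)-2-Ar-5-oxotetrahydrofuran-3-carboxylic acid | O=C1C[C@H](C(=O)O)[C@@H](c2cc(OC)c(OCc3ccccc3)c(Br)c2)O1 | intermediate
9 | (2S,3R)-2-Ar-3-(hydroxymethyl)-5-oxotetrahydrofuran | O=C1C[C@H](CO)[C@@H](c2cc(OC)c(OCc3ccccc3)c(Br)c2)O1 | intermediate
10 | (2S,3R)-2-Ar-3-[(tert-butyldimethylsilyloxy)methyl]-5-oxotetrahydrofuran | O=C1C[C@H](CO[Si](C)(C)C(C)(C)C)[C@@H](c2cc(OC)c(OCc3ccccc3)c(Br)c2)O1 | intermediate
11 | 4-(benzyloxy)-3-methoxybenzyl alcohol | COc1cc(CO)ccc1OCc1ccccc1 | starting material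
12 | 4-(benzyloxy)-3-methoxybenzyl bromide | COc1cc(CBr)ccc1OCc1ccccc1 | intermediate
13 | (2S,3R,4S)-2-Ar-3-(TBSO-methyl)-4-Van-5-oxotetrahydrofuran (all-trans) | O=C1[C@@H](Cc2ccc(OCc3ccccc3)c(OC)c2)[C@H](CO[Si](C)(C)C(C)(C)C)[C@@H](c2cc(OC)c(OCc3ccccc3)c(Br)c2)O1 | intermediate
14 | isovanillin (3-hydroxy-4-methoxybenzaldehyde) | COc1ccc(C=O)cc1O | starting material
15 | 4-methoxy-3-(triisopropylsilyloxy)benzaldehyde | COc1ccc(C=O)cc1O[Si](C(C)C)(C(C)C)C(C)C | intermediate
16 | [4-methoxy-3-(triisopropylsilyloxy)phenyl]methanol | COc1ccc(CO)cc1O[Si](C(C)C)(C(C)C)C(C)C | intermediate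
17 | 4-(bromomethyl)-1-methoxy-2-(triisopropylsilyloxy)benzene | COc1ccc(CBr)cc1O[Si](C(C)C)(C(C)C)C(C)C | intermediate
18 | (2S,3R,4S)-2-Ar-3-(TBSO-methyl)-4-Iso-5-oxotetrahydrofuran (all-trans) | O=C1[C@@H](Cc2ccc(OC)c(O[Si](C(C)C)(C(C)C)C(C)C)c2)[C@H](CO[Si](C)(C)C(C)(C)C)[C@@H](c2cc(OC)c(OCc3ccccc3)c(Br)c2)O1 | intermediate
19 | pinacol boronate of 13 (Bpin in place of Br) | O=C1[C@@H](Cc2ccc(OCc3ccccc3)c(OC)c2)[C@H](CO[Si](C)(C)C(C)(C)C)[C@@H](c2cc(OC)c(OCc3ccccc3)c(B3OC(C)(C)C(C)(C)O3)c2)O1 | intermediate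
20 | 5,5'-linked bis-lactone (vanillyl lactone on ring B, isovanillyl lactone on ring A; both 2,3-trans-3,4-trans) | O=C1[C@@H](Cc2ccc(OCc3ccccc3)c(OC)c2)[C@H](CO[Si](C)(C)C(C)(C)C)[C@@H](c2cc(OC)c(OCc3ccccc3)c(-c3cc([C@H]4OC(=O)[C@@H](Cc5ccc(OC)c(O[Si](C(C)C)(C(C)C)C(C)C)c5)[C@@H]4CO[Si](C)(C)C(C)(C)C)cc(OC)c3OCc3ccccc3)c2)O1 | intermediate
21 | bis(α-hydroxy lactone), each ring (2S,3R,4S): C4 bears OH (cis to the C2 aryl) and benzyl (cis to C3–CH2OTBS) | O=C1[C@](O)(Cc2ccc(OCc3ccccc3)c(OC)c2)[C@H](CO[Si](C)(C)C(C)(C)C)[C@@H](c2cc(OC)c(OCc3ccccc3)c(-c3cc([C@H]4OC(=O)[C@](O)(Cc5ccc(OC)c(O[Si](C(C)C)(C(C)C)C(C)C)c5)[C@@H]4CO[Si](C)(C)C(C)(C)C)cc(OC)c3OCc3ccccc3)c2)O1 | intermediate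
22 | bis-triol (both lactones reduced: benzylic CH(OH), C(OH)(benzyl)CH2OH, CH2OTBS) | OC[C@](O)(Cc1ccc(OCc2ccccc2)c(OC)c1)[C@H](CO[Si](C)(C)C(C)(C)C)[C@H](O)c1cc(OC)c(OCc2ccccc2)c(-c2cc([C@@H](O)[C@@H](CO[Si](C)(C)C(C)(C)C)[C@](O)(CO)Cc3ccc(OC)c(O[Si](C(C)C)(C(C)C)C(C)C)c3)cc(OC)c2OCc2ccccc2)c1 | intermediate
23 | bis-tetrahydrofuran, each ring (2S,3R,4S); ring A, ring B and vanillyl phenols as benzyl ethers, isovanillyl phenol as TIPS ether | COc1ccc(C[C@@]2(O)CO[C@H](c3cc(OC)c(OCc4ccccc4)c(-c4cc([C@H]5OC[C@](O)(Cc6ccc(OCc7ccccc7)c(OC)c6)[C@@H]5CO)cc(OC)c4OCc4ccccc4)c3)[C@H]2CO)cc1O[Si](C(C)C)(C(C)C)C(C)C | intermediate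
24 | bis-tetrahydrofuran with free isovanillyl phenol (formed as its tetrabutylammonium phenoxide) | COc1ccc(C[C@@]2(O)CO[C@H](c3cc(OC)c(OCc4ccccc4)c(-c4cc([C@H]5OC[C@](O)(Cc6ccc(OCc7ccccc7)c(OC)c6)[C@@H]5CO)cc(OC)c4OCc4ccccc4)c3)[C@H]2CO)cc1O | intermediate
25 | bis-tetrahydrofuran isovanillyl pivalate, three aryl benzyl ethers | COc1ccc(C[C@@]2(O)CO[C@H](c3cc(OC)c(OCc4ccccc4)c(-c4cc([C@H]5OC[C@](O)(Cc6ccc(OCc7ccccc7)c(OC)c6)[C@@H]5CO)cc(OC)c4OCc4ccccc4)c3)[C@H]2CO)cc1OC(=O)C(C)(C)C | intermediate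
26 | bis-tetrahydrofuran precursor (isovanillyl O-pivalate, other phenols free) | COc1ccc(C[C@@]2(O)CO[C@H](c3cc(OC)c(O)c(-c4cc([C@H]5OC[C@](O)(Cc6ccc(O)c(OC)c6)[C@@H]5CO)cc(OC)c4O)c3)[C@H]2CO)cc1OC(=O)C(C)(C)C | intermediate
27 | ring-opened p-quinone methide of the vanillyl half (ring B as quinone methide, C5 as CH2OH; methide geometry not defined) | COc1ccc(C[C@@]2(O)CO[C@H](c3cc(OC)c(O)c(C4=CC(=C[C@@H](CO)[C@](O)(CO)Cc5ccc(O)c(OC)c5)C=C(OC)C4=O)c3)[C@H]2CO)cc1OC(=O)C(C)(C)C | intermediate
28 | target mono-pivalate (tetralin 1S,2S,3S; tetrahydrofuran 2S,3R,4S; isovanillyl O-pivalate) | COc1ccc(C[C@@]2(O)CO[C@H](c3cc(OC)c(O)c(-c4cc([C@H]5c6cc(O)c(OC)cc6C[C@@](O)(CO)[C@@H]5CO)cc(OC)c4O)c3)[C@H]2CO)cc1OC(=O)C(C)(C)C | intermediate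
29 | CNP0252244.1 | COc1ccc(C[C@@]2(O)CO[C@H](c3cc(OC)c(O)c(-c4cc([C@H]5c6cc(O)c(OC)cc6C[C@@](O)(CO)[C@@H]5CO)cc(OC)c4O)c3)[C@H]2CO)cc1O | target

## Step count and risks

Total step count: 20. Longest linear sequence: 14 steps (steps 1, 3, 4, 5, 6, 8, 13, 14, 15, 16, 17, 18, 19, 20).

Steps most likely to fail:

1. Step 19. What may go wrong: loss of half-selectivity through slow Friedel–Crafts closure of the pivalate-bearing half on prolonged exposure, together with C2 epimerisation of the surviving ring by repeated ionisation. Fallback (sets out from 13 and 18, returns at 29): the same isomerisation is moved in front of the biaryl coupling, where no half-selectivity is needed. Lactone 13 is hydroxylated (KN(SiMe3)2, then the N-sulfonyloxaziridine) to the vanillyl α-hydroxy lactone F1 and reduced with LiAlH4 to the vanillyl bromo triol F2. TFA in wet CH2Cl2 then removes the silyl ether, closes the tetrahydrofuran and isomerises it on to the O-benzylated bromo aryltetralin F3, and Miyaura borylation (B2pin2, Pd(dppf)Cl2, KOAc) gives the tetralin pinacol boronate F4. Lactone 18 is taken through the same hydroxylation to the isovanillyl α-hydroxy lactone F5 and reduction to the isovanillyl bromo triol F6, and is closed with CSA in CH2Cl2/MeOH to the isovanillyl bromo tetrahydrofuran F7, which stays a benzyl ether and never meets acid as a free phenol. Suzuki–Miyaura coupling of F4 with F7 (Pd(dppf)Cl2, aq. K3PO4) should give the tetralin–tetrahydrofuran tris(benzyl ether) F8; Bu4NF gives the tetralin–tetrahydrofuran phenol F9, and hydrogenolysis (H2, Pd/C) gives 29.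

2. Step 16. What may go wrong: over-reaction of the reversibly formed benzylic cations by C-attack of the benzyl arenes (premature tetralin formation in either half), or incomplete closure through trapping as methyl ethers. Fallback (sets out from 21, returns at 23): the benzylic cation is avoided altogether. i-Bu2AlH at −78 °C reduces both lactones to the bis-lactol F10; Et3SiH with BF3·OEt2 at −78 °C reduces the C5 oxocarbenium ions, so that the C2–O bonds never break, and should give the silyl-protected bis-tetrahydrofuran F11; PPTS in MeOH removes the two primary TBS ethers to give 23.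

3. Step 14. What may go wrong: incomplete double enolisation of the dimer, addition of an enolate to the sulfonimine by-product, and erosion of facial selectivity at the two quaternary centres. Fallback (sets out from 20, returns at 21): a Rubottom-type oxidation replaces the enolate oxidation. KN(SiMe3)2 and Me3SiCl trap both enolates as the bis(trimethylsilyl ketene acetal) F12; dimethyldioxirane in acetone at −78 °C should epoxidise the neutral ketene acetals from the face anti to the C3 substituent, and citric acid work-up gives 21.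

## Further compounds

F1 | step 19 | vanillyl α-hydroxy lactone (2S,3R,4S)-2-Ar-4-hydroxy-3-(TBSO-methyl)-4-Van-5-oxotetrahydrofuran | O=C1[C@](O)(Cc2ccc(OCc3ccccc3)c(OC)c2)[C@H](CO[Si](C)(C)C(C)(C)C)[C@@H](c2cc(OC)c(OCc3ccccc3)c(Br)c2)O1
F2 | step 19 | vanillyl bromo triol | OC[C@](O)(Cc1ccc(OCc2ccccc2)c(OC)c1)[C@H](CO[Si](C)(C)C(C)(C)C)[C@H](O)c1cc(OC)c(OCc2ccccc2)c(Br)c1
F3 | step 19 | O-benzylated bromo aryltetralin (1S,2S,3S)-1-Ar-7-(benzyloxy)-2,3-bis(hydroxymethyl)-6-methoxytetralin-3-ol | COc1cc([C@H]2c3cc(OCc4ccccc4)c(OC)cc3C[C@@](O)(CO)[C@@H]2CO)cc(Br)c1OCc1ccccc1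
F4 | step 19 | tetralin pinacol boronate (Bpin in place of Br in F3) | COc1cc([C@H]2c3cc(OCc4ccccc4)c(OC)cc3C[C@@](O)(CO)[C@@H]2CO)cc(B2OC(C)(C)C(C)(C)O2)c1OCc1ccccc1
F5 | step 19 | isovanillyl α-hydroxy lactone (2S,3R,4S)-2-Ar-4-hydroxy-3-(TBSO-methyl)-4-Iso-5-oxotetrahydrofuran | O=C1[C@](O)(Cc2ccc(OC)c(O[Si](C(C)C)(C(C)C)C(C)C)c2)[C@H](CO[Si](C)(C)C(C)(C)C)[C@@H](c2cc(OC)c(OCc3ccccc3)c(Br)c2)O1
F6 | step 19 | isovanillyl bromo triol | OC[C@](O)(Cc1ccc(OC)c(O[Si](C(C)C)(C(C)C)C(C)C)c1)[C@H](CO[Si](C)(C)C(C)(C)C)[C@H](O)c1cc(OC)c(OCc2ccccc2)c(Br)c1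
F7 | step 19 | isovanillyl bromo tetrahydrofuran (2S,3R,4S)-2-Ar-3-(hydroxymethyl)-4-Iso-tetrahydrofuran-4-ol | COc1ccc(C[C@@]2(O)CO[C@H](c3cc(OC)c(OCc4ccccc4)c(Br)c3)[C@H]2CO)cc1O[Si](C(C)C)(C(C)C)C(C)C
F8 | step 19 | tetralin–tetrahydrofuran tris(benzyl ether) with isovanillyl O-TIPS | COc1ccc(C[C@@]2(O)CO[C@H](c3cc(OC)c(OCc4ccccc4)c(-c4cc([C@H]5c6cc(OCc7ccccc7)c(OC)cc6C[C@@](O)(CO)[C@@H]5CO)cc(OC)c4OCc4ccccc4)c3)[C@H]2CO)cc1O[Si](C(C)C)(C(C)C)C(C)C
F9 | step 19 | tetralin–tetrahydrofuran tris(benzyl ether) with free isovanillyl phenol | COc1ccc(C[C@@]2(O)CO[C@H](c3cc(OC)c(OCc4ccccc4)c(-c4cc([C@H]5c6cc(OCc7ccccc7)c(OC)cc6C[C@@](O)(CO)[C@@H]5CO)cc(OC)c4OCc4ccccc4)c3)[C@H]2CO)cc1O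
F10 | step 16 | bis-lactol (both C5 as CH(OH), anomeric centres not defined) | OC1[C@](O)(Cc2ccc(OCc3ccccc3)c(OC)c2)[C@H](CO[Si](C)(C)C(C)(C)C)[C@@H](c2cc(OC)c(OCc3ccccc3)c(-c3cc([C@H]4OC(O)[C@](O)(Cc5ccc(OC)c(O[Si](C(C)C)(C(C)C)C(C)C)c5)[C@@H]4CO[Si](C)(C)C(C)(C)C)cc(OC)c3OCc3ccccc3)c2)O1
F11 | step 16 | bis-tetrahydrofuran with both CH2OTBS groups and isovanillyl O-TIPS | COc1ccc(C[C@@]2(O)CO[C@H](c3cc(OC)c(OCc4ccccc4)c(-c4cc([C@H]5OC[C@](O)(Cc6ccc(OCc7ccccc7)c(OC)c6)[C@@H]5CO[Si](C)(C)C(C)(C)C)cc(OC)c4OCc4ccccc4)c3)[C@H]2CO[Si](C)(C)C(C)(C)C)cc1O[Si](C(C)C)(C(C)C)C(C)C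
F12 | step 14 | bis(trimethylsilyl ketene acetal) of 20 | C[Si](C)(C)OC1=C(Cc2ccc(OCc3ccccc3)c(OC)c2)[C@H](CO[Si](C)(C)C(C)(C)C)[C@@H](c2cc(OC)c(OCc3ccccc3)c(-c3cc([C@H]4OC(O[Si](C)(C)C)=C(Cc5ccc(OC)c(O[Si](C(C)C)(C(C)C)C(C)C)c5)[C@@H]4CO[Si](C)(C)C(C)(C)C)cc(OC)c3OCc3ccccc3)c2)O1
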